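**Retrosynthetic overview**
1. The angelate is put on the C4 carbinol by Yamaguchi esterification near the end; the two phenols travel as MOM ethers and are freed last.
2. Key disconnection C5–C5a: the oxepine is closed by 7-exo-dig cyclisation of an aryl radical (from an ortho-iodo aryl ether) onto a terminal propargylic-alcohol alkyne. This one step makes the seven-membered ring and the exocyclic methylene (last ring formed).
3. The acyclic precursor comes from an α-aryloxy-γ-alkynyl-γ-butyrolactone: Mitsunobu etherification with inversion sets C2, then 2 MeMgBr turn the lactone carbonyl into C(CH3)2OH and release the C4 carbinol.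
4. The cis-hydroxy lactone (temporary ring, formed second, opened before the radical step) comes from a catalytic asymmetric ynone–glyoxylate aldol (C2) and a hydroxyl-directed anti reduction (C4).
5. The benzene ring is bought as resorcinol and dressed by two directed ortho-metalations (CH3, then OH) and ortho-iodination.

Assumption: 4-(trimethylsilyl)but-3-yn-2-one is bought as but-3-yn-2-one carrying a Me3Si protecting group on the alkyne; resorcinol, ethyl glyoxylate (toluene solution) and angelic acid are bought as such.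

**Route**

Step 1
Reactants: 1 resorcinol
Product: 2 1,3-bis(methoxymethoxy)benzene
Conditions: NaH, MOMCl, DMF, 0 °C to rt
Reagents that add atoms: chloromethyl methyl ether (MOMCl), COCCl
Why: Williamson O-alkylation of the bis-phenoxide installs two MOM acetals that protect the phenols and direct the two lithiations that follow; no stereocentre is involved.

Step 2
Reactants: 2 1,3-bis(methoxymethoxy)benzene
Product: 4 1,3-bis(methoxymethoxy)-2-methylbenzene, via aryllithium 3 (not isolated)
Conditions: n-BuLi, THF, 0 °C to rt; MeI, -78 °C to rt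
Reagents that add atoms: iodomethane, CI
Why: Directed ortho-metalation removes the proton flanked by both OMOM groups (doubly coordinated, most acidic) and the aryllithium is methylated by SN2 on MeI.

Step 3
Reactants: 4 1,3-bis(methoxymethoxy)-2-methylbenzene
Product: 7 2,4-bis(methoxymethoxy)-3-methylphenol, via aryllithium 5 (not isolated), via arylboronate 6 (not isolated)
Conditions: n-BuLi, TMEDA, THF, 0 °C; B(OMe)3, -78 °C to rt; 30% H2O2, 0 °C to rt
Reagents that add atoms: hydrogen peroxide, OO
Why: A second directed ortho-metalation next to an OMOM group (both such ring positions are equivalent) is followed by borylation and boronate oxidation (1,2-aryl shift from B to O), giving the phenol oxygen that becomes O1.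

Step 4
Reactants: 7 2,4-bis(methoxymethoxy)-3-methylphenol
Product: 8 6-iodo-2,4-bis(methoxymethoxy)-3-methylphenol
Conditions: I2, NaHCO3, THF/H2O, 0 °C, dark
Reagents that add atoms: iodine, II
Why: Electrophilic aromatic iodination runs through the phenoxide, which outweighs the two acetal ethers and whose only free ortho/para position is C6, so the radical precursor lands on the future C5a.

Step 5
Reactants: 9 4-(trimethylsilyl)but-3-yn-2-one; 10 ethyl glyoxylate
Product: 11 ethyl (2R)-2-hydroxy-4-oxo-6-(trimethylsilyl)hex-5-ynoate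
Conditions: (S,S)-ProPhenol (10 mol %), Et2Zn (20 mol %), 4 Å MS, THF, 0 °C to rt
Reagents that add atoms: none
Why: Direct catalytic asymmetric aldol addition of a methyl ynone (Trost dinuclear zinc–ProPhenol catalysis): the zinc enolate adds to one face of the bound glyoxylate aldehyde and sets the 2R carbinol; the sense of induction for this acceptor is not established, so the mirror-image ligand is used if 2S is found.

Step 6
Reactants: 11 ethyl (2R)-2-hydroxy-4-oxo-6-(trimethylsilyl)hex-5-ynoate
Product: 13 (3R,5R)-3-hydroxy-5-[(trimethylsilyl)ethynyl]oxolan-2-one, via anti-diol ester 12 (not isolated)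
Conditions: Me4NBH(OAc)3, MeCN/AcOH, -30 °C; then TsOH (cat.), CH2Cl2, rt
Reagents that add atoms: none
Why: Evans–Saksena hydroxyl-directed reduction delivers hydride intramolecularly through a chair transition state to give the 1,3-anti diol (new 4R centre, the future C4), and acid-catalysed lactonisation of the anti-2,4-dihydroxy ester gives the cis-lactone.

Step 7
Reactants: 8 6-iodo-2,4-bis(methoxymethoxy)-3-methylphenol; 13 (3R,5R)-3-hydroxy-5-[(trimethylsilyl)ethynyl]oxolan-2-one
Product: 14 (3S,5R)-3-[6-iodo-2,4-bis(methoxymethoxy)-3-methylphenoxy]-5-[(trimethylsilyl)ethynyl]oxolan-2-one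
Conditions: PPh3, DIAD, PhMe, 0 °C to rt
Reagents that add atoms: none
Why: Mitsunobu etherification: the phenoxide displaces the oxyphosphonium group at the activated lactone α-carbon by SN2 from the face anti to the alkynyl group, inverting C3 (3R to 3S), which is C2 (S) of the target.

Step 8
Reactants: 14 (3S,5R)-3-[6-iodo-2,4-bis(methoxymethoxy)-3-methylphenoxy]-5-[(trimethylsilyl)ethynyl]oxolan-2-one
Product: 16 (3R,5S)-5-[6-iodo-2,4-bis(methoxymethoxy)-3-methylphenoxy]-6-methylhept-1-yne-3,6-diol, via silylalkyne diol 15 (not isolated)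
Conditions: MeMgBr (4 equiv), THF, -40 to 0 °C; then MeOH, K2CO3, rt
Reagents that add atoms: methylmagnesium bromide, C[Mg]Br
Why: Double Grignard addition to the lactone carbonyl builds the C(CH3)2OH group and releases the propargylic alkoxide with both stereocentres untouched, and base-catalysed methanolysis then removes the alkynyl silyl group.

Step 9
Reactants: 16 (3R,5S)-5-[6-iodo-2,4-bis(methoxymethoxy)-3-methylphenoxy]-6-methylhept-1-yne-3,6-diol
Product: 17 (2S,4R)-2-(2-hydroxypropan-2-yl)-7,9-bis(methoxymethoxy)-8-methyl-5-methylidene-2,3,4,5-tetrahydro-1-benzoxepin-4-ol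
Conditions: Bu3SnH (1.3 equiv, syringe pump), AIBN, PhH (5 mM), 80 °C
Reagents that add atoms: none
Why: Tin hydride-mediated aryl radical cyclisation: Bu3Sn• abstracts iodine, the σ-aryl radical adds 7-exo-dig to the proximal carbon of the terminal alkyne (C5–C5a bond), and the exocyclic vinyl radical takes H from Bu3SnH to give the 5-methylidene oxepine with C2 and C4 unchanged.

Step 10
Reactants: 17 (2S,4R)-2-(2-hydroxypropan-2-yl)-7,9-bis(methoxymethoxy)-8-methyl-5-methylidene-2,3,4,5-tetrahydro-1-benzoxepin-4-ol; 18 angelic acid [(2Z)-2-methylbut-2-enoic acid]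
Product: 20 (2S,4R)-2-(2-hydroxypropan-2-yl)-7,9-bis(methoxymethoxy)-8-methyl-5-methylidene-2,3,4,5-tetrahydro-1-benzoxepin-4-yl (2Z)-2-methylbut-2-enoate, via mixed anhydride 19 (not isolated)
Conditions: 18, 2,4,6-trichlorobenzoyl chloride, Et3N, PhMe, rt; then 17, 75 °C
Reagents that add atoms: none
Why: Yamaguchi esterification through the angelic 2,4,6-trichlorobenzoic mixed anhydride acylates only the secondary allylic alcohol (the tertiary one is inert) with retention at C4 and, run without DMAP, without Z to E isomerisation of the angelate.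

Step 11
Reactants: 20 (2S,4R)-2-(2-hydroxypropan-2-yl)-7,9-bis(methoxymethoxy)-8-methyl-5-methylidene-2,3,4,5-tetrahydro-1-benzoxepin-4-yl (2Z)-2-methylbut-2-enoate
Product: 21 (2S,4R)-7,9-dihydroxy-2-(2-hydroxypropan-2-yl)-8-methyl-5-methylidene-2,3,4,5-tetrahydro-1-benzoxepin-4-yl (2Z)-2-methylbut-2-enoate (CNP0160456.1)
Conditions: HCl (0.5 M in MeOH), THF, 0 °C to rt
Reagents that add atoms: none
Why: Acid-catalysed acetal exchange (methanolysis) cleaves the two aryl MOM ethers as dimethoxymethane under conditions mild enough to keep the angelate, the tertiary alcohol and the exocyclic alkene.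

**Compound list**

1 | resorcinol (benzene-1,3-diol) | Oc1cccc(O)c1 | starting material
2 | 1,3-bis(methoxymethoxy)benzene | COCOc1cccc(OCOC)c1 | intermediate
3 | [2,6-bis(methoxymethoxy)phenyl]lithium | COCOc1cccc(OCOC)c1[Li] | intermediate
4 | 1,3-bis(methoxymethoxy)-2-methylbenzene | COCOc1cccc(OCOC)c1C | intermediate
5 | [2,4-bis(methoxymethoxy)-3-methylphenyl]lithium | COCOc1ccc([Li])c(OCOC)c1C | intermediate
6 | dimethyl [2,4-bis(methoxymethoxy)-3-methylphenyl]boronate | COCOc1ccc(B(OC)OC)c(OCOC)c1C | intermediate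
7 | 2,4-bis(methoxymethoxy)-3-methylphenol | COCOc1ccc(O)c(OCOC)c1C | intermediate
8 | 6-iodo-2,4-bis(methoxymethoxy)-3-methylphenol | COCOc1cc(I)c(O)c(OCOC)c1C | intermediate
9 | 4-(trimethylsilyl)but-3-yn-2-one | CC(=O)C#C[Si](C)(C)C | starting material
10 | ethyl glyoxylate (ethyl oxoacetate) | CCOC(=O)C=O | starting material
11 | ethyl (2R)-2-hydroxy-4-oxo-6-(trimethylsilyl)hex-5-ynoate | CCOC(=O)[C@H](O)CC(=O)C#C[Si](C)(C)C | intermediate
12 | ethyl (2R,4R)-2,4-dihydroxy-6-(trimethylsilyl)hex-5-ynoate | CCOC(=O)[C@H](O)C[C@@H](O)C#C[Si](C)(C)C | intermediate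
13 | (3R,5R)-3-hydroxy-5-[(trimethylsilyl)ethynyl]oxolan-2-one (cis) | O=C1O[C@@H](C#C[Si](C)(C)C)C[C@H]1O | intermediate
14 | (3S,5R)-3-[6-iodo-2,4-bis(methoxymethoxy)-3-methylphenoxy]-5-[(trimethylsilyl)ethynyl]oxolan-2-one (trans) | O=C1O[C@@H](C#C[Si](C)(C)C)C[C@@H]1Oc2c(I)cc(OCOC)c(C)c2OCOC | intermediate
15 | (3R,5S)-5-[6-iodo-2,4-bis(methoxymethoxy)-3-methylphenoxy]-6-methyl-1-(trimethylsilyl)hept-1-yne-3,6-diol | COCOc1cc(I)c(O[C@H](C(C)(C)O)C[C@@H](O)C#C[Si](C)(C)C)c(OCOC)c1C | intermediate
16 | (3R,5S)-5-[6-iodo-2,4-bis(methoxymethoxy)-3-methylphenoxy]-6-methylhept-1-yne-3,6-diol | COCOc1cc(I)c(O[C@H](C(C)(C)O)C[C@@H](O)C#C)c(OCOC)c1C | intermediate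
17 | (2S,4R)-2-(2-hydroxypropan-2-yl)-7,9-bis(methoxymethoxy)-8-methyl-5-methylidene-2,3,4,5-tetrahydro-1-benzoxepin-4-ol | C=C1c2cc(OCOC)c(C)c(OCOC)c2O[C@H](C(C)(C)O)C[C@H]1O | intermediate
18 | angelic acid, (2Z)-2-methylbut-2-enoic acid | O=C(O)/C(C)=C\C | starting material
19 | (2Z)-2-methylbut-2-enoic 2,4,6-trichlorobenzoic anhydride | O=C(OC(=O)c1c(Cl)cc(Cl)cc1Cl)/C(C)=C\C | intermediate
20 | (2S,4R)-2-(2-hydroxypropan-2-yl)-7,9-bis(methoxymethoxy)-8-methyl-5-methylidene-2,3,4,5-tetrahydro-1-benzoxepin-4-yl (2Z)-2-methylbut-2-enoate | C=C1c2cc(OCOC)c(C)c(OCOC)c2O[C@H](C(C)(C)O)C[C@H]1OC(=O)/C(C)=C\C | intermediate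
21 | (2S,4R)-7,9-dihydroxy-2-(2-hydroxypropan-2-yl)-8-methyl-5-methylidene-2,3,4,5-tetrahydro-1-benzoxepin-4-yl (2Z)-2-methylbut-2-enoate | C=C1c2cc(O)c(C)c(O)c2O[C@H](C(C)(C)O)C[C@H]1OC(=O)/C(C)=C\C | target

**Step count and risks**

Total steps: 11. Longest linear sequence: 9 (steps 1–4, then 7–11, from resorcinol); the lactone branch (steps 5–6) joins at step 7.

Steps most likely to fail:

Step 9 (radical ring closure). A seven-membered closure competes with premature reduction of the aryl radical and with its addition to the solvent. It also competes with 1,5- and 1,6-hydrogen transfer from C3–H and C4–H. The exocyclic vinyl radical could also take the C2 hydrogen by a 1,5-shift, which would scramble C2. The fallback sets out from 16 and comes back at 17. It is a palladium-catalysed reductive Heck cyclisation (Pd(OAc)2, PPh3, HCO2Na, Et4NCl, DMF, 80 °C): oxidative addition into the C–I bond, 7-exo-dig syn-carbopalladation of the alkyne, and formate reduction of the vinylpalladium species. It passes through no compound outside the list (entry F0).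

Step 7 (Mitsunobu with a 2,6-disubstituted phenol). The hindered phenoxide may attack slowly, and the oxyphosphonium lactone may instead eliminate to the butenolide. The fallback sets out from 13 and comes back at 14. Compound 13 is converted (Tf2O, 2,6-lutidine, CH2Cl2, -78 °C) into (3R,5R)-2-oxo-5-[(trimethylsilyl)ethynyl]oxolan-3-yl trifluoromethanesulfonate F1. The pre-formed potassium phenoxide of 8 (K2CO3, 18-crown-6, MeCN, -20 °C) then displaces the triflate by SN2 with the same inversion.

Step 11 (acidic MOM removal on the finished ester). The allylic angelate may solvolyse or transpose, and acid may add to the electron-rich 1,1-disubstituted aryl alkene. The fallback sets out from 17 and comes back at 21; it moves the acid step in front of the esterification and changes the phenol protection to silyl: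
- The MOM groups of 17 are cleaved (HCl, MeOH, rt) to give (2S,4R)-2-(2-hydroxypropan-2-yl)-8-methyl-5-methylidene-2,3,4,5-tetrahydro-1-benzoxepine-4,7,9-triol F2.
- The two phenols are silylated (TBSCl, imidazole, DMF, 0 °C) to give (2S,4R)-7,9-bis{[tert-butyl(dimethyl)silyl]oxy}-2-(2-hydroxypropan-2-yl)-8-methyl-5-methylidene-2,3,4,5-tetrahydro-1-benzoxepin-4-ol F3.
- Yamaguchi esterification with 18 (via 19) gives (2S,4R)-7,9-bis{[tert-butyl(dimethyl)silyl]oxy}-2-(2-hydroxypropan-2-yl)-8-methyl-5-methylidene-2,3,4,5-tetrahydro-1-benzoxepin-4-yl (2Z)-2-methylbut-2-enoate F4.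
- Buffered fluoride (TBAF, AcOH, THF, 0 °C) gives 21.

Further compounds
F0 | step 9 | none | none
F1 | step 7 | (3R,5R)-2-oxo-5-[(trimethylsilyl)ethynyl]oxolan-3-yl trifluoromethanesulfonate | O=C1O[C@@H](C#C[Si](C)(C)C)C[C@H]1OS(=O)(=O)C(F)(F)F
F2 | step 11 | (2S,4R)-2-(2-hydroxypropan-2-yl)-8-methyl-5-methylidene-2,3,4,5-tetrahydro-1-benzoxepine-4,7,9-triol | C=C1c2cc(O)c(C)c(O)c2O[C@H](C(C)(C)O)C[C@H]1O
F3 | step 11 | (2S,4R)-7,9-bis{[tert-butyl(dimethyl)silyl]oxy}-2-(2-hydroxypropan-2-yl)-8-methyl-5-methylidene-2,3,4,5-tetrahydro-1-benzoxepin-4-ol | C=C1c2cc(O[Si](C)(C)C(C)(C)C)c(C)c(O[Si](C)(C)C(C)(C)C)c2O[C@H](C(C)(C)O)C[C@H]1O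
F4 | step 11 | (2S,4R)-7,9-bis{[tert-butyl(dimethyl)silyl]oxy}-2-(2-hydroxypropan-2-yl)-8-methyl-5-methylidene-2,3,4,5-tetrahydro-1-benzoxepin-4-yl (2Z)-2-methylbut-2-enoate | C=C1c2cc(O[Si](C)(C)C(C)(C)C)c(C)c(O[Si](C)(C)C(C)(C)C)c2O[C@H](C(C)(C)O)C[C@H]1OC(=O)/C(C)=C\C
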